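## The problem

The target is a furanoheliangolide, numbered here as a germacrane: a ten-membered carbocycle from C1 (ketone) to C10 (quaternary, methyl C14), methyl C15 on C4, a lactone O–C6/C7–C11–C12 and the exocyclic methylene C13. An oxygen bridges C3 and C10, so that C10–C1(=O)–C2=C3–O is a 3(2H)-furanone and the carbocycle becomes a bicyclo[6.2.1] system whose nine-membered oxacycle holds the (Z)-C4=C5 olefin; any ring closure therefore has to overcome medium-ring strain. A trans-fused α-methylene-γ-butyrolactone sits on C6/C7, and C8 carries an (E)-2-(acetoxymethyl)but-2-enoate. There are four stereocentres (6S, 7S, 8R, 10R): C6 can control C7 because they are neighbours on a five-membered ring, and the C10 hydroxyl can control C8 through a 1,3-anti directed reduction, but C10 is insulated from C6/C7 by C8 and C9 and needs its own source of chirality. The fragile groups are the methylene lactone (Michael acceptor), the side-chain allylic acetate (open to SN2′ attack by amines and bases), the cross-conjugated furanone dienone, and the lactone itself, which can migrate to a free C8 hydroxyl. The enabling feature is that O–C6–C7–C11–C12 is a butyrolactone in which C7 is β and C11 is α to the carbonyl. A butenolide carrying only the C6 centre can therefore receive C8 as a nucleophile at C7 and C13 as an electrophile at C11 in one operation.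

## Retrosynthesis

**Methylene last.** Target 40 is traced to the 13-dimethylamino-11,13-dihydro compound 38 by cutting nothing in the skeleton. The C11=C13 bond is to arise by N-methylation (39) and β-elimination. Late methylenation of a lactone enolate would instead put strong base on the dienone and the side chain. The amine is the form in which C13 arrives in the key step, and it tolerates the basic and acidic steps in between.

**Ring closure at C4=C5.** Amine 38 is opened at the C4=C5 olefin to diene 37, which has a vinyl group on C6 and an isopropenyl group on the finished furanone. Closing C2–C3 by aldol or Claisen chemistry would need a C3 aldehyde or ester made in the presence of the lactone, and ten-membered closures of that kind are poorly precedented. With the furanone in place, metathesis closes only a nine-membered oxacycle and the ring dictates the Z geometry. The forward step must form a trisubstituted olefin and tolerate the amine, which is masked by protonation.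

**Side chain.** Ester 37 is cut at the C8–O acyl bond into alcohol 29 and acid 35. The acid is attached late because its allylic acetate and enoate would not survive lithium amides and would otherwise be exposed for many steps to the substrate's own tertiary amine. Acid 35 comes from tert-butyl acrylate 30 and acetaldehyde 31 by a Baylis–Hillman reaction (32), acetylation (33), allylic transposition to the thermodynamic E ester 34, and acidolysis.

**Furanone.** Alcohol 29 comes from silyl ether 28. The furanone of 28 is cut at C3–O (cyclodehydration of hydroxy diketone 27) and at C2–C3 (aldol of methyl ketone 24 with methacrolein 25, giving 26). Methacrolein brings C3, C4, C15 and the second metathesis olefin. The C8 oxygen stays silylated, so only the C10 hydroxyl can close onto C3.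

**C5 and C1 oxidation levels.** Ketone 24 comes from keto aldehyde 23 by methylenation. 23 comes from triol 22 by one double oxidation, and 22 from tris-silyl ether 21 by selective removal of the primary silyl ether and the triethylsilyl ether. Silyl ether 21 comes from diol 20 by silylation of the secondary hydroxyl. No skeletal bond is cut in this stretch; it only brings both termini to the right oxidation state together.

**C8.** Diol 20 is traced to β-hydroxy ketone 19. The C8 carbinol is to be set 1,3-anti to the C10 hydroxyl by intramolecular hydride delivery, which matches the 8R,10R pattern of the target.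

**C9–C10.** Ketone 19 is cut at C9–C10 into methyl ketone 14 and (S)-3-(triethylsilyloxy)butan-2-one 18. Pyruvate or butanedione would give no facial control, and chiral Lewis-acid catalysis (for example Cu(OTf)2–bis(oxazoline), divalent copper) is blocked by the basic amine. The lactate-derived α-silyloxy centre of 18 directs the addition by Felkin control and is later oxidised to the C1 carbonyl, so it leaves no trace. Ketone 18 comes from ethyl (S)-lactate 15 via 16 and 17.

**Key disconnection.** Amino keto lactone 14 is cut at C7–C8 and C11–C13 into butenolide 7, lithium bis(1-ethoxyvinyl)cuprate 10 and Eschenmoser's salt 11. Three components and two bonds give a precursor with a single stereocentre. The forward step must add 1,4 anti to the C6 substituent and trap the enolate (12) on carbon before the enol ether (13) is hydrolysed.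

**Starting materials.** Butenolide 7 comes from D-glutamic acid 1 through lactone acid 2, alcohol 3, silyl ether 4 and selenide/selenoxide 5/6. Cuprate 10 comes from two equivalents of ethyl vinyl ether 8 via 1-ethoxyvinyllithium 9.

## Roads not taken

**Alternative 1:** Cut C1–C2. The acyclic bromomethyl enone aldehyde A1 would be treated with SmI2 (divalent samarium). The samarium enolate at C2 adds to the C1 aldehyde and closes the ten-membered ring as β-hydroxy ketone A2, which is oxidised to the 1,3-diketone and cyclised to the furanone.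
- Merits: the ring closes by C–C bond formation of a type known for medium rings, the 1,3-dioxygen pattern appears directly, and the route is convergent.
- Weak points: A1 already carries the free methylene lactone, which is a substrate for one-electron reduction. The samarium dienolate is vinylogous to the C6 lactone oxygen and can expel it or scramble the Z olefin. The aldehyde is neopentylic and α-silyloxy, a motif SmI2 can cleave reductively.
- Comparison: this road is more convergent and reaches the diketone level in fewer redox steps than the chosen plan. The chosen plan sets against this a masked methylene that is indifferent to the ring-closing reagent, and C6/C7 fixed in the first C–C bond-forming step.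

**Alternative 2:** Cut C2–C3 through a transannular acyl shift. The nine-membered lactone A3 (the C10 oxygen acylated by C3, an acetyl group on C10) would be enolised with LiN(SiMe3)2. C2 attacks the lactone carbonyl through a five-membered transition state, and acid dehydration gives the bridged furanone A4.
- Merits: the C2–C3 bond, the furanone and the carbocycle form in one entropically favoured operation. In endgame step economy this is better than the chosen plan, which spends an aldol, an oxidation–cyclodehydration and a metathesis on the same result.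
- Weak points: A3 requires acylating a tertiary α-keto alcohol into a strained nine-membered (Z)-enoate lactone. The amide base then meets the free methylene lactone and the allylic C6 ester.
- Comparison: the chosen plan builds the furanone by intermolecular and five-ring events on an open chain and keeps the methylene masked while bases are used.

**Alternative 3:** Make the ten-membered ring by cleavage. A tetralin is dearomatised (Li, liquid NH3) to octalenone A5, whose tetrasubstituted C1=C6 ring-fusion olefin is cleaved with ozone and then Me2S to the 1,3,6-triketone A6.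
- Merits: no macrocyclisation is needed, so for making the ring this is the most reliable of the four. C7, C8 and C10 can be set on a six-membered ring.
- Weak points: A6 has three ketones that must be told apart, including a 1,4-dicarbonyl pair prone to transannular condensation. C4 is epimerisable and must still become the (Z)-C4=C5 olefin. C6 must be reduced and lactonised with the right configuration, C13 is still missing, and absolute configuration must be introduced at the aromatic stage.
- Comparison: the chosen plan has the weaker ring-forming step but obtains the C6 oxygen, C7, C8 and C13 with absolute stereochemistry from the chiral pool in one step.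

Key step: step 6

## Route

Assumption: C11 of the amino lactones is drawn as the 11S epimer expected from trans aminomethylation; this centre is removed in step 25, so its purity does not matter.
Assumption: compound 26 is carried as a mixture of C3 carbinol epimers, both of which converge on diketone 27.

Step 1
Reactants: 1 D-glutamic acid
Product: 2 (R)-5-oxotetrahydrofuran-2-carboxylic acid
Conditions: NaNO2, aq. HCl, 0 °C → rt
Reagents that add atoms: none
Why: Diazotisation with neighbouring-group participation: the α-carboxylate displaces N2 and the γ-carboxylate opens the α-lactone, so two inversions retain the (R) centre.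

Step 2
Reactants: 2 (R)-5-oxotetrahydrofuran-2-carboxylic acid
Product: 3 (R)-5-(hydroxymethyl)dihydrofuran-2(3H)-one
Conditions: BH3·SMe2, THF, 0 °C → rt; MeOH
Reagents that add atoms: none
Why: Chemoselective borane reduction of a carboxylic acid beside a lactone.

Step 3
Reactants: 3 (R)-5-(hydroxymethyl)dihydrofuran-2(3H)-one
Product: 4 (R)-5-{[(tert-butyldimethylsilyl)oxy]methyl}dihydrofuran-2(3H)-one
Conditions: t-BuMe2SiCl, imidazole, DMF, rt
Reagents that add atoms: tert-butyldimethylsilyl chloride, CC(C)(C)[Si](C)(C)Cl
Why: Standard silylation of a primary alcohol; the primary silyl ether is chosen so that it can later be removed in the presence of a secondary one.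

Step 4
Reactants: 4 (R)-5-{[(tert-butyldimethylsilyl)oxy]methyl}dihydrofuran-2(3H)-one
Product: 7 (R)-5-{[(tert-butyldimethylsilyl)oxy]methyl}furan-2(5H)-one, via phenylselanyl lactone 5 (not isolated), via selenoxide 6 (not isolated)
Conditions: LiN(i-Pr)2, THF, −78 °C; PhSeBr; then AcOH, 30% H2O2, 0 °C → rt
Reagents that add atoms: none
Why: α-Selenenylation of the lactone enolate, oxidation and syn selenoxide elimination; the only β-hydrogens are on C4, so the endocyclic butenolide forms and C5 is untouched.

Step 5
Reactants: 8 ethyl vinyl ether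
Product: 10 lithium bis(1-ethoxyvinyl)cuprate LiCu[C(OEt)=CH2]2 (monovalent copper; used cold in solution), via 1-ethoxyvinyllithium 9 (not isolated)
Conditions: 8 (2.0 equiv per copper), t-BuLi (2.0 equiv), THF, −78 → 0 °C; CuI (1.0 equiv), THF–Et2O, −78 → −40 °C
Reagents that add atoms: ethyl vinyl ether (second equivalent), C=COCC; tert-butyllithium, [Li]C(C)(C)C; cuprous iodide CuI, [Cu]I
Why: α-Lithiation of two equivalents of the enol ether, then transmetalation of two 1-ethoxyvinyllithium units onto one CuI, gives the Gilman homocuprate and LiI; the reagent is an established acetyl anion equivalent.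

Step 6
Reactants: 7 (R)-5-{[(tert-butyldimethylsilyl)oxy]methyl}furan-2(5H)-one; 10 lithium bis(1-ethoxyvinyl)cuprate; 11 N,N-dimethylmethyleneiminium iodide (Eschenmoser's salt)
Product: 14 (3S,4R,5R)-4-acetyl-3-[(dimethylamino)methyl]-5-{[(tert-butyldimethylsilyl)oxy]methyl}dihydrofuran-2(3H)-one, via lithium lactone enolate 12 (not isolated), via enol ether Mannich base 13 (not isolated)
Conditions: 10 (1.3 equiv), THF–Et2O, −78 °C; 11 (2.0 equiv), −78 → −20 °C; aq. citric acid, THF, 0 °C; NaHCO3
Reagents that add atoms: water, O
Why: The Gilman reagent 10 forms a d–π* complex with the enoate of 7 and transfers one 1-ethoxyvinyl ligand to C7 by oxidative addition–reductive elimination, leaving lithium lactone enolate 12; this is conjugate addition of an α-alkoxyvinyl cuprate used as an acetyl anion equivalent. The iminium ion of 11 then alkylates 12 at C11 (Mannich reaction of a preformed enolate); the closest known reaction type is tandem cuprate 1,4-addition to 5-substituted butenolides with enolate capture by Eschenmoser's salt. No ring is closed. C7 is set by the C6 stereocentre: the silyloxymethyl group shields one face of the planar butenolide, so the cuprate enters anti and gives the 6,7-trans lactone. C11 is set by the new C7 substituent, the iminium ion approaching anti to it; this centre is lost again in step 25. The step needs 1,4- over 1,2-addition, which the soft copper reagent secures, and attack of the iminium ion on the enolate and not on the enol ether, which the far higher nucleophilicity of the lithium enolate at low temperature secures; the spent (1-ethoxyvinyl)copper is a poor nucleophile and is destroyed in the acid work-up. Citric acid then hydrolyses the enol ether of 13 to the C8 methyl ketone without touching the primary silyl ether, the carbonyl oxygen coming from water.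

Step 7
Reactants: 15 ethyl (S)-lactate
Product: 16 ethyl (S)-2-(triethylsilyloxy)propanoate
Conditions: Et3SiCl, imidazole, DMF, 0 °C → rt
Reagents that add atoms: triethylsilyl chloride, CC[Si](CC)(CC)Cl
Why: Standard silylation; a non-chelating silyl ether is wanted for Felkin control in step 10.

Step 8
Reactants: 16 ethyl (S)-2-(triethylsilyloxy)propanoate
Product: 17 (S)-N-methoxy-N-methyl-2-(triethylsilyloxy)propanamide
Conditions: MeNH(OMe)·HCl, i-PrMgCl, THF, −20 → 0 °C
Reagents that add atoms: N,O-dimethylhydroxylamine hydrochloride, CNOC.Cl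
Why: Weinreb amide formation from an ester with the magnesium amide; the α-centre is not epimerised under these conditions.

Step 9
Reactants: 17 (S)-N-methoxy-N-methyl-2-(triethylsilyloxy)propanamide
Product: 18 (S)-3-(triethylsilyloxy)butan-2-one
Conditions: MeMgBr, THF, 0 °C
Reagents that add atoms: methylmagnesium bromide, C[Mg]Br
Why: Weinreb ketone synthesis; the chelated tetrahedral intermediate prevents over-addition.

Step 10
Reactants: 14 (3S,4R,5R)-4-acetyl-3-[(dimethylamino)methyl]-5-{[(tert-butyldimethylsilyl)oxy]methyl}dihydrofuran-2(3H)-one; 18 (S)-3-(triethylsilyloxy)butan-2-one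
Product: 19 (3S,4R,5R)-3-[(dimethylamino)methyl]-4-[(3R,4S)-3-hydroxy-3-methyl-4-(triethylsilyloxy)pentanoyl]-5-{[(tert-butyldimethylsilyl)oxy]methyl}dihydrofuran-2(3H)-one
Conditions: LiN(i-Pr)2 (1.05 equiv), THF, −78 °C; 18; AcOH, −78 °C
Reagents that add atoms: none
Why: Kinetic deprotonation at the methyl group (C9) of the ketone and aldol addition to the activated α-silyloxy ketone forms C9–C10. C10 is set by polar Felkin–Anh control: the enolate attacks anti to the C–OSiEt3 bond and past the hydrogen of the lactate centre, which gives 10R from the (S)-ketone.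

Step 11
Reactants: 19 the β-hydroxy ketone from step 10
Product: 20 (3S,4S,5R)-4-[(1R,3R,4S)-1,3-dihydroxy-3-methyl-4-(triethylsilyloxy)pentyl]-3-[(dimethylamino)methyl]-5-{[(tert-butyldimethylsilyl)oxy]methyl}dihydrofuran-2(3H)-one
Conditions: Me4NBH(OAc)3, MeCN–AcOH, −30 °C
Reagents that add atoms: none
Why: Evans–Saksena reduction: the C10 hydroxyl exchanges onto boron and delivers hydride intramolecularly through a chair transition state, setting C8 (R) 1,3-anti to C10. The amine is protonated and inert.

Step 12
Reactants: 20 the anti diol from step 11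
Product: 21 (3S,4R,5R)-4-[(1R,3R,4S)-1-[(tert-butyldimethylsilyl)oxy]-3-hydroxy-3-methyl-4-(triethylsilyloxy)pentyl]-3-[(dimethylamino)methyl]-5-{[(tert-butyldimethylsilyl)oxy]methyl}dihydrofuran-2(3H)-one
Conditions: t-BuMe2SiOTf (1.1 equiv), 2,6-lutidine, CH2Cl2, −78 °C
Reagents that add atoms: tert-butyldimethylsilyl trifluoromethanesulfonate, CC(C)(C)[Si](C)(C)OS(=O)(=O)C(F)(F)F
Why: Silylation of the secondary C8 hydroxyl; the tertiary C10 hydroxyl does not react at this temperature. Capping C8 also stops lactone migration to that oxygen.

Step 13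
Reactants: 21 the tris-silyl ether from step 12
Product: 22 (3S,4R,5R)-4-[(1R,3R,4S)-1-[(tert-butyldimethylsilyl)oxy]-3,4-dihydroxy-3-methylpentyl]-3-[(dimethylamino)methyl]-5-(hydroxymethyl)dihydrofuran-2(3H)-one
Conditions: HF·pyridine, pyridine, THF, 0 °C → rt
Reagents that add atoms: none
Why: Rate-controlled desilylation: the primary tert-butyldimethylsilyl ether and the triethylsilyl ether cleave well before the hindered secondary silyl ether at C8.

Step 14
Reactants: 22 the triol from step 13
Product: 23 (2R,3R,4S)-3-[(1R,3R)-1-[(tert-butyldimethylsilyl)oxy]-3-hydroxy-3-methyl-4-oxopentyl]-4-[(dimethylamino)methyl]-5-oxotetrahydrofuran-2-carbaldehyde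
Conditions: (COCl)2, DMSO, CH2Cl2, −78 °C; Et3N, −78 → −30 °C
Reagents that add atoms: none
Why: Swern oxidation takes C5 to the aldehyde and C1 to the ketone in one operation; the tertiary alcohol and the amine are untouched. The aldehyde is used at once to protect C6 from epimerisation.

Step 15
Reactants: 23 the keto aldehyde from step 14
Product: 24 (3S,4R,5S)-4-[(1R,3R)-1-[(tert-butyldimethylsilyl)oxy]-3-hydroxy-3-methyl-4-oxopentyl]-3-[(dimethylamino)methyl]-5-ethenyldihydrofuran-2(3H)-one
Conditions: Ph3PCH3Br (1.5 equiv), KN(SiMe3)2 (1.4 equiv), THF, −78 → −20 °C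
Reagents that add atoms: methyltriphenylphosphonium bromide, C[P+](c1ccccc1)(c1ccccc1)c1ccccc1.[Br-]
Why: Wittig methylenation; at low temperature and with only a small excess of ylide the aldehyde reacts far faster than the hindered α-quaternary ketone, and the short cold reaction limits epimerisation at C6.

Step 16
Reactants: 24 the vinyl methyl ketone from step 15; 25 methacrolein
Product: 26 (3S,4R,5S)-4-[(1R,3R)-1-[(tert-butyldimethylsilyl)oxy]-3,6-dihydroxy-3,7-dimethyl-4-oxooct-7-en-1-yl]-3-[(dimethylamino)methyl]-5-ethenyldihydrofuran-2(3H)-one (C3 carbinol epimers)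
Conditions: LiN(i-Pr)2 (2.2 equiv), THF, −78 °C; 25; AcOH, −78 °C
Reagents that add atoms: none
Why: Aldol addition of the alkoxide–enolate dianion of an α-hydroxy methyl ketone to an enal (1,2-addition) forms C2–C3. C2 is the only enolisable position of the ketone because C10 is quaternary.

Step 17
Reactants: 26 the aldol from step 16
Product: 28 (3S,4R,5S)-4-{(1R)-1-[(tert-butyldimethylsilyl)oxy]-2-[(2R)-2-methyl-3-oxo-5-(prop-1-en-2-yl)-2,3-dihydrofuran-2-yl]ethyl}-3-[(dimethylamino)methyl]-5-ethenyldihydrofuran-2(3H)-one, via hydroxy diketone 27 (not isolated)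
Conditions: Dess–Martin periodinane, CH2Cl2, 0 °C → rt; then TsOH·H2O (1.5 equiv), rt
Reagents that add atoms: none
Why: Oxidation of the allylic carbinol gives the α′-hydroxy 1,3-diketone, which undergoes acid-catalysed cyclodehydration to the 3(2H)-furanone. Only the C10 hydroxyl is free, so the C3–O bond forms without competition from C8.

Step 18
Reactants: 28 the silylated furanone from step 17
Product: 29 (3S,4S,5S)-3-[(dimethylamino)methyl]-5-ethenyl-4-{(1R)-1-hydroxy-2-[(2R)-2-methyl-3-oxo-5-(prop-1-en-2-yl)-2,3-dihydrofuran-2-yl]ethyl}dihydrofuran-2(3H)-one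
Conditions: HF·pyridine, THF, 0 °C → rt
Reagents that add atoms: none
Why: Fluoride-mediated cleavage of the secondary silyl ether; the furanone, the lactone and the amine are stable to buffered HF.

Step 19
Reactants: 30 tert-butyl acrylate; 31 acetaldehyde
Product: 32 tert-butyl 3-hydroxy-2-methylenebutanoate (racemic)
Conditions: DABCO (cat.), neat, rt
Reagents that add atoms: none
Why: Baylis–Hillman reaction; the carbinol centre is removed two steps later.

Step 20
Reactants: 32 tert-butyl 3-hydroxy-2-methylenebutanoate
Product: 33 tert-butyl 3-acetoxy-2-methylenebutanoate (racemic)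
Conditions: Ac2O, Et3N, DMAP (cat.), CH2Cl2, 0 °C → rt
Reagents that add atoms: acetic anhydride, CC(=O)OC(C)=O
Why: Standard acetylation of a secondary allylic alcohol.

Step 21
Reactants: 33 tert-butyl 3-acetoxy-2-methylenebutanoate
Product: 34 tert-butyl (E)-2-(acetoxymethyl)but-2-enoate
Conditions: DABCO (cat.), THF, reflux
Reagents that add atoms: none
Why: Amine-catalysed SN2′–SN2′ allylic transposition of a Baylis–Hillman acetate to the more substituted olefin; the E isomer (methyl trans to the ester) is the thermodynamic product.

Step 22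
Reactants: 34 tert-butyl (E)-2-(acetoxymethyl)but-2-enoate
Product: 35 (E)-2-(acetoxymethyl)but-2-enoic acid
Conditions: CF3CO2H, CH2Cl2, 0 °C → rt
Reagents that add atoms: none
Why: Acidolysis of the tert-butyl ester frees the acid without touching the primary acetate.

Step 23
Reactants: 29 the C8 alcohol from step 18; 35 (E)-2-(acetoxymethyl)but-2-enoic acid
Product: 37 (1R)-1-{(2S,3S,4S)-4-[(dimethylamino)methyl]-2-ethenyl-5-oxotetrahydrofuran-3-yl}-2-[(2R)-2-methyl-3-oxo-5-(prop-1-en-2-yl)-2,3-dihydrofuran-2-yl]ethyl (2E)-2-(acetoxymethyl)but-2-enoate, via mixed anhydride 36 (not isolated)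
Conditions: 2,4,6-Cl3C6H2COCl, Et3N, toluene, rt; 29, DMAP, rt
Reagents that add atoms: none
Why: Yamaguchi esterification of a hindered secondary alcohol. The acid is the thermodynamically stable E isomer, so acyl-pyridinium formation cannot erode its geometry.

Step 24
Reactants: 37 the diene ester from step 23
Product: 38 (11S)-13-(dimethylamino)-11,13-dihydro derivative of the target (6S 7S 8R 10R; 4Z)
Conditions: RuCl2(=CH-C6H4-2-O-i-Pr)(H2IMes) (second-generation Hoveyda–Grubbs catalyst), TsOH·H2O (1.05 equiv), ClCH2CH2Cl, high dilution, 80 °C; NaHCO3 wash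
Reagents that add atoms: none
Why: Ring-closing metathesis between the C6 vinyl group and the furanone isopropenyl group forms C4=C5 with loss of ethylene. The nine-membered ring enforces the Z olefin, the amine is protected as its ammonium salt, and the trisubstituted side-chain enoate is inert.

Step 25
Reactants: 38 the amine from step 24
Product: 40 target CNP0176571.1 (6S 7S 8R 10R; 4Z; side chain 2E), via methiodide 39 (not isolated)
Conditions: MeI, MeCN, rt; then aq. NaHCO3, EtOAc, rt
Reagents that add atoms: none
Why: Quaternisation of the Mannich base and E1cB elimination of trimethylamine unveil the α-methylene lactone; the acidic C11 hydrogen lets bicarbonate suffice, which spares the esters.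

## Compound list

1 | D-glutamic acid | N[C@H](CCC(=O)O)C(=O)O | starting material
2 | (R)-5-oxotetrahydrofuran-2-carboxylic acid | OC(=O)[C@H]1CCC(=O)O1 | intermediate
3 | (R)-5-(hydroxymethyl)dihydrofuran-2(3H)-one | OC[C@H]1CCC(=O)O1 | intermediate
4 | (R)-5-{[(tert-butyldimethylsilyl)oxy]methyl}dihydrofuran-2(3H)-one | CC(C)(C)[Si](C)(C)OC[C@H]1CCC(=O)O1 | intermediate
5 | (5R)-5-{[(tert-butyldimethylsilyl)oxy]methyl}-3-(phenylselanyl)dihydrofuran-2(3H)-one (C3 epimers) | CC(C)(C)[Si](C)(C)OC[C@H]1CC([Se]c2ccccc2)C(=O)O1 | intermediate (not isolated)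
6 | selenoxide of 5 | CC(C)(C)[Si](C)(C)OC[C@H]1CC([Se](=O)c2ccccc2)C(=O)O1 | intermediate (not isolated)
7 | (R)-5-{[(tert-butyldimethylsilyl)oxy]methyl}furan-2(5H)-one | O=C1C=C[C@H](CO[Si](C)(C)C(C)(C)C)O1 | intermediate
8 | ethyl vinyl ether | C=COCC | starting material
9 | 1-ethoxyvinyllithium | C=C([Li])OCC | intermediate (not isolated)
10 | lithium bis(1-ethoxyvinyl)cuprate | C=C(OCC)[Cu-]C(=C)OCC.[Li+] | intermediate
11 | N,N-dimethylmethyleneiminium iodide (Eschenmoser's salt) | C=[N+](C)C.[I-] | starting material
12 | lithium (4R,5R)-5-{[(tert-butyldimethylsilyl)oxy]methyl}-4-(1-ethoxyvinyl)-4,5-dihydrofuran-2-olate | [Li]OC1=C[C@@H](C(=C)OCC)[C@H](CO[Si](C)(C)C(C)(C)C)O1 | intermediate (not isolated)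
13 | (3S,4R,5R)-3-[(dimethylamino)methyl]-4-(1-ethoxyvinyl)-5-{[(tert-butyldimethylsilyl)oxy]methyl}dihydrofuran-2(3H)-one | O=C1[C@H](CN(C)C)[C@@H](C(=C)OCC)[C@H](CO[Si](C)(C)C(C)(C)C)O1 | intermediate (not isolated)
14 | (3S,4R,5R)-4-acetyl-3-[(dimethylamino)methyl]-5-{[(tert-butyldimethylsilyl)oxy]methyl}dihydrofuran-2(3H)-one | O=C1[C@H](CN(C)C)[C@@H](C(C)=O)[C@H](CO[Si](C)(C)C(C)(C)C)O1 | intermediate
15 | ethyl (S)-lactate | C[C@H](O)C(=O)OCC | starting material
16 | ethyl (S)-2-(triethylsilyloxy)propanoate | C[C@H](O[Si](CC)(CC)CC)C(=O)OCC | intermediate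
17 | (S)-N-methoxy-N-methyl-2-(triethylsilyloxy)propanamide | C[C@H](O[Si](CC)(CC)CC)C(=O)N(C)OC | intermediate
18 | (S)-3-(triethylsilyloxy)butan-2-one | C[C@H](O[Si](CC)(CC)CC)C(C)=O | intermediate
19 | (3S,4R,5R)-3-[(dimethylamino)methyl]-4-[(3R,4S)-3-hydroxy-3-methyl-4-(triethylsilyloxy)pentanoyl]-5-{[(tert-butyldimethylsilyl)oxy]methyl}dihydrofuran-2(3H)-one | O=C1[C@H](CN(C)C)[C@@H](C(=O)C[C@@](C)(O)[C@H](C)O[Si](CC)(CC)CC)[C@H](CO[Si](C)(C)C(C)(C)C)O1 | intermediate
20 | (3S,4S,5R)-4-[(1R,3R,4S)-1,3-dihydroxy-3-methyl-4-(triethylsilyloxy)pentyl]-3-[(dimethylamino)methyl]-5-{[(tert-butyldimethylsilyl)oxy]methyl}dihydrofuran-2(3H)-one | O=C1[C@H](CN(C)C)[C@@H]([C@H](O)C[C@@](C)(O)[C@H](C)O[Si](CC)(CC)CC)[C@H](CO[Si](C)(C)C(C)(C)C)O1 | intermediate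
21 | (3S,4R,5R)-4-[(1R,3R,4S)-1-[(tert-butyldimethylsilyl)oxy]-3-hydroxy-3-methyl-4-(triethylsilyloxy)pentyl]-3-[(dimethylamino)methyl]-5-{[(tert-butyldimethylsilyl)oxy]methyl}dihydrofuran-2(3H)-one | O=C1[C@H](CN(C)C)[C@@H]([C@H](O[Si](C)(C)C(C)(C)C)C[C@@](C)(O)[C@H](C)O[Si](CC)(CC)CC)[C@H](CO[Si](C)(C)C(C)(C)C)O1 | intermediate
22 | (3S,4R,5R)-4-[(1R,3R,4S)-1-[(tert-butyldimethylsilyl)oxy]-3,4-dihydroxy-3-methylpentyl]-3-[(dimethylamino)methyl]-5-(hydroxymethyl)dihydrofuran-2(3H)-one | O=C1[C@H](CN(C)C)[C@@H]([C@H](O[Si](C)(C)C(C)(C)C)C[C@@](C)(O)[C@H](C)O)[C@H](CO)O1 | intermediate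
23 | (2R,3R,4S)-3-[(1R,3R)-1-[(tert-butyldimethylsilyl)oxy]-3-hydroxy-3-methyl-4-oxopentyl]-4-[(dimethylamino)methyl]-5-oxotetrahydrofuran-2-carbaldehyde | O=C1[C@H](CN(C)C)[C@@H]([C@H](O[Si](C)(C)C(C)(C)C)C[C@@](C)(O)C(C)=O)[C@H](C=O)O1 | intermediate
24 | (3S,4R,5S)-4-[(1R,3R)-1-[(tert-butyldimethylsilyl)oxy]-3-hydroxy-3-methyl-4-oxopentyl]-3-[(dimethylamino)methyl]-5-ethenyldihydrofuran-2(3H)-one | O=C1[C@H](CN(C)C)[C@@H]([C@H](O[Si](C)(C)C(C)(C)C)C[C@@](C)(O)C(C)=O)[C@H](C=C)O1 | intermediate
25 | methacrolein | C=C(C)C=O | starting material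
26 | (3S,4R,5S)-4-[(1R,3R)-1-[(tert-butyldimethylsilyl)oxy]-3,6-dihydroxy-3,7-dimethyl-4-oxooct-7-en-1-yl]-3-[(dimethylamino)methyl]-5-ethenyldihydrofuran-2(3H)-one (C3 carbinol epimers) | O=C1[C@H](CN(C)C)[C@@H]([C@H](O[Si](C)(C)C(C)(C)C)C[C@@](C)(O)C(=O)CC(O)C(C)=C)[C@H](C=C)O1 | intermediate
27 | (3S,4R,5S)-4-[(1R,3R)-1-[(tert-butyldimethylsilyl)oxy]-3-hydroxy-3,7-dimethyl-4,6-dioxooct-7-en-1-yl]-3-[(dimethylamino)methyl]-5-ethenyldihydrofuran-2(3H)-one | O=C1[C@H](CN(C)C)[C@@H]([C@H](O[Si](C)(C)C(C)(C)C)C[C@@](C)(O)C(=O)CC(=O)C(C)=C)[C@H](C=C)O1 | intermediate (not isolated)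
28 | (3S,4R,5S)-4-{(1R)-1-[(tert-butyldimethylsilyl)oxy]-2-[(2R)-2-methyl-3-oxo-5-(prop-1-en-2-yl)-2,3-dihydrofuran-2-yl]ethyl}-3-[(dimethylamino)methyl]-5-ethenyldihydrofuran-2(3H)-one | O=C1[C@H](CN(C)C)[C@@H]([C@H](O[Si](C)(C)C(C)(C)C)C[C@@]2(C)OC(C(C)=C)=CC2=O)[C@H](C=C)O1 | intermediate
29 | (3S,4S,5S)-3-[(dimethylamino)methyl]-5-ethenyl-4-{(1R)-1-hydroxy-2-[(2R)-2-methyl-3-oxo-5-(prop-1-en-2-yl)-2,3-dihydrofuran-2-yl]ethyl}dihydrofuran-2(3H)-one | O=C1[C@H](CN(C)C)[C@@H]([C@H](O)C[C@@]2(C)OC(C(C)=C)=CC2=O)[C@H](C=C)O1 | intermediate
30 | tert-butyl acrylate | C=CC(=O)OC(C)(C)C | starting material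
31 | acetaldehyde | CC=O | starting material
32 | tert-butyl 3-hydroxy-2-methylenebutanoate (racemic) | CC(O)C(=C)C(=O)OC(C)(C)C | intermediate
33 | tert-butyl 3-acetoxy-2-methylenebutanoate (racemic) | CC(OC(C)=O)C(=C)C(=O)OC(C)(C)C | intermediate
34 | tert-butyl (E)-2-(acetoxymethyl)but-2-enoate | C/C=C(\COC(C)=O)C(=O)OC(C)(C)C | intermediate
35 | (E)-2-(acetoxymethyl)but-2-enoic acid | C/C=C(\COC(C)=O)C(=O)O | intermediate
36 | (E)-2-(acetoxymethyl)but-2-enoic 2,4,6-trichlorobenzoic anhydride | C/C=C(\COC(C)=O)C(=O)OC(=O)c1c(Cl)cc(Cl)cc1Cl | intermediate (not isolated)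
37 | (1R)-1-{(2S,3S,4S)-4-[(dimethylamino)methyl]-2-ethenyl-5-oxotetrahydrofuran-3-yl}-2-[(2R)-2-methyl-3-oxo-5-(prop-1-en-2-yl)-2,3-dihydrofuran-2-yl]ethyl (2E)-2-(acetoxymethyl)but-2-enoate | O=C1[C@H](CN(C)C)[C@@H]([C@H](OC(=O)/C(=C/C)COC(C)=O)C[C@@]2(C)OC(C(C)=C)=CC2=O)[C@H](C=C)O1 | intermediate
38 | (11S)-13-(dimethylamino)-11,13-dihydro derivative of the target (6S,7S,8R,10R; 4Z) | CN(C)C[C@H]1C(=O)O[C@H]2/C=C(/C)C3=CC(=O)[C@@](C)(C[C@@H](OC(=O)/C(=C/C)COC(C)=O)[C@H]12)O3 | intermediate
39 | N-methyl ammonium iodide of 38 | C[N+](C)(C)C[C@H]1C(=O)O[C@H]2/C=C(/C)C3=CC(=O)[C@@](C)(C[C@@H](OC(=O)/C(=C/C)COC(C)=O)[C@H]12)O3.[I-] | intermediate (not isolated)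
40 | CNP0176571.1: (6S,7S,8R,10R)-3,10-epoxy-1-oxogermacra-2,4(Z),11(13)-trien-12,6-olide 8-[(E)-2-(acetoxymethyl)but-2-enoate] | C=C1C(=O)O[C@H]2/C=C(/C)C3=CC(=O)[C@@](C)(C[C@@H](OC(=O)/C(=C/C)COC(C)=O)[C@H]12)O3 | target

## Step count and least certain steps

Total: 25 steps. Longest linear sequence: 17 steps (1–4, 6, 10–18, 23–25).

**Step 6 (key step).** The most likely failure is incomplete capture of the copper–lithium enolate aggregate by the iminium salt, so that protonation on work-up competes. Aminomethylation of the electron-rich enol ether is a second risk, because alkenyl cuprate enolates are sluggish nucleophiles. Fallback: separate the two events. Butenolide 7 and cuprate 10 are combined and quenched with NH4Cl to give the conjugate adduct, (4R,5R)-4-(1-ethoxyvinyl)-5-{[(tert-butyldimethylsilyl)oxy]methyl}dihydrofuran-2(3H)-one F1. A clean lithium enolate is then regenerated from it with LiN(i-Pr)2 and treated with 11. This rejoins the route at 13 and, after the same hydrolysis, at 14.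

**Step 10.** The acceptor is an enolisable ketone, so proton transfer between enolate and acceptor and retro-aldol reversal can drain the adduct. Lithium chelation to the silyloxy oxygen could also erode the Felkin preference at C10. Fallback: change from a closed lithium transition state to an open, Lewis-acid-mediated one. Ketone 14 is converted (LiN(i-Pr)2, Me3SiCl) into its trimethylsilyl enol ether F2. This is added to 18 with excess BF3·OEt2 (Mukaiyama aldol; non-chelating, with the amine saturated by the first equivalent), returning to 19.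

**Step 11.** Exchange of the tertiary C10 hydroxyl onto boron may be slow, letting undirected reduction compete and lowering the anti selectivity. Fallback: switch from substrate direction to reagent control. Ketone 19 is reduced with the (S)-oxazaborolidine (Corey–Bakshi–Shibata) catalyst and catecholborane. The C7 branch is treated as the large group, which gives 20 directly; no new compound is involved (F0).

**Step 24.** The ruthenium carbene may fail to engage the hindered, electron-poor isopropenyl group. Strain in the bridged nine-membered ring may also divert the loaded vinyl terminus into dimerisation. Fallback: reverse the order of ring formation. The open hydroxy ketone 26 is cyclised by the same metathesis to the less strained ten-membered carbocycle F3. Oxidation and acid then form the furanone transannularly to give the bridged silyl ether F4, and HF·pyridine frees the C8 alcohol F5. Yamaguchi esterification of F5 with 35 rejoins the route at 38.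

**Step 25.** The trimethylamine released, or the base, may attack the side-chain allylic acetate (SN2′) or add to the new methylene lactone. Fallback: replace anti E1cB elimination of the ammonium salt by a thermal syn elimination. Amine 38 is oxidised with m-chloroperbenzoic acid at low temperature to the N-oxide F6, which undergoes Cope elimination on warming to give 40 without liberating trimethylamine and without added base.

## Further compounds

F1 | step 6 | (4R,5R)-4-(1-ethoxyvinyl)-5-{[(tert-butyldimethylsilyl)oxy]methyl}dihydrofuran-2(3H)-one | O=C1C[C@@H](C(=C)OCC)[C@H](CO[Si](C)(C)C(C)(C)C)O1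
F2 | step 10 | (3S,4R,5R)-3-[(dimethylamino)methyl]-4-[1-(trimethylsilyloxy)vinyl]-5-{[(tert-butyldimethylsilyl)oxy]methyl}dihydrofuran-2(3H)-one | O=C1[C@H](CN(C)C)[C@@H](C(=C)O[Si](C)(C)C)[C@H](CO[Si](C)(C)C(C)(C)C)O1
F0 | step 11 | none | none
F3 | step 24 | ten-membered carbocyclic C3 carbinol, C1 ketone, C10 alcohol, C8 silyl ether, 13-dimethylamino lactone (4Z) | CN(C)C[C@H]1C(=O)O[C@H]2/C=C(/C)C(O)CC(=O)[C@](C)(O)C[C@@H](O[Si](C)(C)C(C)(C)C)[C@H]12
F4 | step 24 | C8 tert-butyldimethylsilyl ether of the bridged furanone, 13-dimethylamino-11,13-dihydro series | CN(C)C[C@H]1C(=O)O[C@H]2/C=C(/C)C3=CC(=O)[C@@](C)(C[C@@H](O[Si](C)(C)C(C)(C)C)[C@H]12)O3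
F5 | step 24 | C8 alcohol of the bridged furanone, 13-dimethylamino-11,13-dihydro series | CN(C)C[C@H]1C(=O)O[C@H]2/C=C(/C)C3=CC(=O)[C@@](C)(C[C@@H](O)[C@H]12)O3
F6 | step 25 | N-oxide of 38 | C[N+](C)([O-])C[C@H]1C(=O)O[C@H]2/C=C(/C)C3=CC(=O)[C@@](C)(C[C@@H](OC(=O)/C(=C/C)COC(C)=O)[C@H]12)O3
A1 | alternative 1 | acyclic bromomethyl (Z)-enone with C1 aldehyde, C8 and C10 silyl ethers and the methylene lactone | BrCC(=O)/C(C)=C\[C@@H]1OC(=O)C(=C)[C@H]1[C@H](O[Si](C)(C)C(C)(C)C)C[C@@](C)(O[Si](CC)(CC)CC)C=O
A2 | alternative 1 | ten-membered β-hydroxy ketone fused to the lactone (C1 carbinol as one epimer) | O[C@@H]1CC(=O)/C(C)=C\[C@@H]2OC(=O)C(=C)[C@H]2[C@H](O[Si](C)(C)C(C)(C)C)C[C@@]1(C)O[Si](CC)(CC)CC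
A3 | alternative 2 | nine-membered (Z)-enoate lactone on the C10 oxygen carrying the C10 acetyl group | C=C1C(=O)O[C@H]2/C=C(/C)C(=O)O[C@@](C)(C(C)=O)C[C@@H](O[Si](C)(C)C(C)(C)C)[C@H]12
A4 | alternative 2 | C8 O-silyl ether of the deacylated target | C=C1C(=O)O[C@H]2/C=C(/C)C3=CC(=O)[C@@](C)(C[C@@H](O[Si](C)(C)C(C)(C)C)[C@H]12)O3
A5 | alternative 3 | Birch-derived octalenone with the C1=C6 ring-fusion olefin (C4 as one epimer) | COC(=O)C[C@H]1[C@H](O[Si](C)(C)C(C)(C)C)C[C@@](C)(O)C2=C1C[C@H](C)C(=O)C2
A6 | alternative 3 | ten-membered 1,3,6-triketone with the C10 tertiary alcohol (C4 as one epimer) | COC(=O)C[C@H]1[C@H](O[Si](C)(C)C(C)(C)C)C[C@@](C)(O)C(=O)CC(=O)[C@@H](C)CC1=O
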